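The flavone's ring A is hexasubstituted, with oxygen on C5, C7 and C8a in a 1,3,5 pattern and the C4 carbonyl on C4a between two of them; C6 bears the methyl and C8 the methoxy group. This alternation is that of a folded poly-β-carbonyl chain, so everything rests on disconnecting the ring-fusion bond C4a–C8a. The precursor is an open-chain methyl 3,5,7-trioxooctanoate with the future C8 methoxy on C2, the C6 methyl on C4 and a terminal methoxymethyl ketone (future C4 and C3). A single base-mediated Claisen condensation closes ring A with all six substituents placed. Three enolate acylations assemble the chain; C-aroylation and acid cyclodehydration then build ring C.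

Key step: step 4

Remark on the chemistry: the target has no stereocentre. The open-chain poly-carbonyl intermediates and both non-isolated intermediates are keto/enol or diastereomer mixtures with configurationally labile CH centres, so they are drawn without stereodescriptors. The two N-methoxy-N-methylamides and 4-methoxybenzoyl chloride are assumed to be purchased.

Step 1
Reactants: 1 methyl methoxyacetate; 2 propanoyl chloride
Product: 3 methyl 2-methoxy-3-oxopentanoate
Conditions: 1 (2.1 equiv), LiN(iPr)2 (2.1 equiv), THF, −78 °C; then 2 (1.0 equiv), −78 °C; 1 M HCl
Reagents that add atoms: none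
Why: Crossed Claisen C-acylation of the lithium enolate of an α-alkoxy ester by an acid chloride at low temperature, in which the second equivalent of enolate deprotonates the β-keto ester as it forms and so prevents a second acylation.

Step 2
Reactants: 3 methyl 2-methoxy-3-oxopentanoate; 4 N-methoxy-N-methylacetamide
Product: 5 methyl 2-methoxy-4-methyl-3,5-dioxohexanoate
Conditions: LiN(iPr)2 (2.2 equiv), THF, −78 → 0 °C; then 4 (1.2 equiv), −78 → 0 °C; cold 1 M HCl
Reagents that add atoms: none
Why: γ-Acylation of a β-keto ester dianion: the second deprotonation occurs at the ethyl CH2, whose carbanion adds to the N-methoxy-N-methylamide to give a chelated tetrahedral adduct that releases the ketone only on acidic work-up, so neither over-addition nor quenching of the dianion by the more acidic diketone can occur.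

Step 3
Reactants: 5 methyl 2-methoxy-4-methyl-3,5-dioxohexanoate; 6 N,2-dimethoxy-N-methylacetamide
Product: 7 methyl 2,8-dimethoxy-4-methyl-3,5,7-trioxooctanoate
Conditions: LiN(iPr)2 (3.3 equiv), THF, −78 → 0 °C; then 6 (1.2 equiv), −78 → −20 °C; cold 1 M HCl; crude 7 used at once
Reagents that add atoms: none
Why: Terminal acylation of the trianion of a 3,5-diketo ester (Claisen-type): once the two CH acids between carbonyl groups are ionised, the third deprotonation takes place at the terminal methyl group, whose carbanion is the only strongly nucleophilic site and attacks the N-methoxy-N-methylamide.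

Step 4
Reactants: 7 methyl 2,8-dimethoxy-4-methyl-3,5,7-trioxooctanoate
Product: 9 2-methoxy-1-(2,4,6-trihydroxy-3-methoxy-5-methylphenyl)ethan-1-one, via cyclohexane-1,3,5-trione 8 (not isolated)
Conditions: NaOMe (6 equiv), degassed MeOH, 0 °C → rt, Ar; then 1 M HCl, 0 °C
Reagents that add atoms: none
Why: Excess methoxide converts 7 into its polyanion, in which the carbanion at the unsubstituted chain methylene C6 (future C4a), flanked by the C5 and C7 ketones, adds to the ester carbonyl C1 (future C8a); loss of methoxide gives trione 8, which tautomerises three times to the arene 9. The closest known reaction type is the alkoxide- or hydroxide-promoted intramolecular ester condensation by which open-chain 3,5,7-triketo esters fold into acylphloroglucinols, the same folding that polyketide synthases of the chalcone type perform. Ring A closes in a 6-exo-trig acyl substitution (Dieckmann-like) that makes only the C4a–C8a bond, and no stereocentre results since all six ring carbons become sp2. The step needs the ester condensation to prevail over aldol and lactone closures: the C2 methoxy leaves the C2-to-C7 aldol adduct with a quaternary carbon that blocks dehydration to a resorcylate, so it reverts, the competing C8 carbanion is stabilised by one ketone only, and the pyranone from O-acylation is reopened by methoxide, so that irreversible aromatisation of 8 drains these equilibria. A large excess of alkoxide in dry methanol keeps every ketone masked as its enolate against retro-Claisen cleavage, leaves the ester as the only acceptor without saponifying it, and argon protects the easily oxidised phenoxide of 9.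

Step 5
Reactants: 9 2-methoxy-1-(2,4,6-trihydroxy-3-methoxy-5-methylphenyl)ethan-1-one; 10 4-methoxybenzoyl chloride
Product: 11 2-methoxy-1-(4-methoxyphenyl)-3-(2,4,6-trihydroxy-3-methoxy-5-methylphenyl)propane-1,3-dione
Conditions: LiN(SiMe3)2 (5.5 equiv), THF, −78 → −10 °C; then 10 (1.05 equiv), −78 °C → rt; 1 M HCl
Reagents that add atoms: none
Why: Claisen-type C-aroylation of the lithium polyanion of a polyhydroxyaryl ketone (the protecting-group-free variant of the Baker–Venkataraman route): aggregated lithium phenoxides are poor O-nucleophiles at low temperature whereas the α-methoxy enolate carbon is acylated, and the extra equivalent of base takes up the acidic proton of the 1,3-diketone as it forms.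

Step 6
Reactants: 11 2-methoxy-1-(4-methoxyphenyl)-3-(2,4,6-trihydroxy-3-methoxy-5-methylphenyl)propane-1,3-dione
Product: 13 5,7-dihydroxy-3,8-dimethoxy-2-(4-methoxyphenyl)-6-methyl-4H-chromen-4-one, via 2-hydroxychromanone hemiketal 12 (not isolated)
Conditions: TsOH·H2O (10 mol %), ClCH2CH2Cl, 70 °C
Reagents that add atoms: none
Why: Acid-catalysed cyclodehydration of an o-hydroxyaryl 1,3-diketone (the closing stage of a Baker–Venkataraman flavone synthesis): the hydroxyl that adds to the aroyl carbonyl must turn its O–H bond away from the side chain, which for the C8a hydroxyl points it at the C8 methoxy oxygen (an internal hydrogen-bond acceptor) but for the C5 hydroxyl pushes it against the C6 methyl, while the C5 hydroxyl stays chelated to the C4 carbonyl, so closure of the O1–C8a ring is expected to be preferred in a non-competing solvent and hemiketal 12 then loses water to the pyranone.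

Compound list
1 | methyl methoxyacetate | COCC(=O)OC | starting material
2 | propanoyl chloride | CCC(Cl)=O | starting material
3 | methyl 2-methoxy-3-oxopentanoate (racemic, labile centre) | CCC(=O)C(OC)C(=O)OC | intermediate
4 | N-methoxy-N-methylacetamide | CC(=O)N(C)OC | starting material
5 | methyl 2-methoxy-4-methyl-3,5-dioxohexanoate (keto/enol mixture) | CC(=O)C(C)C(=O)C(OC)C(=O)OC | intermediate
6 | N,2-dimethoxy-N-methylacetamide | COCC(=O)N(C)OC | starting material
7 | methyl 2,8-dimethoxy-4-methyl-3,5,7-trioxooctanoate (keto/enol mixture) | COCC(=O)CC(=O)C(C)C(=O)C(OC)C(=O)OC | intermediate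
8 | 2-methoxy-4-(methoxyacetyl)-6-methylcyclohexane-1,3,5-trione (tautomer mixture, not isolated) | COCC(=O)C1C(=O)C(OC)C(=O)C(C)C1=O | intermediate
9 | 2-methoxy-1-(2,4,6-trihydroxy-3-methoxy-5-methylphenyl)ethan-1-one | COCC(=O)c1c(O)c(OC)c(O)c(C)c1O | intermediate
10 | 4-methoxybenzoyl chloride | COc1ccc(cc1)C(Cl)=O | starting material
11 | 2-methoxy-1-(4-methoxyphenyl)-3-(2,4,6-trihydroxy-3-methoxy-5-methylphenyl)propane-1,3-dione (keto/enol mixture) | COc1ccc(cc1)C(=O)C(OC)C(=O)c1c(O)c(OC)c(O)c(C)c1O | intermediate
12 | 2,5,7-trihydroxy-3,8-dimethoxy-2-(4-methoxyphenyl)-6-methyl-2,3-dihydro-4H-chromen-4-one (2-hydroxychromanone hemiketal, diastereomer mixture, not isolated) | COc1ccc(cc1)C1(O)Oc2c(OC)c(O)c(C)c(O)c2C(=O)C1OC | intermediate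
13 | 5,7-dihydroxy-3,8-dimethoxy-2-(4-methoxyphenyl)-6-methyl-4H-chromen-4-one | COc1ccc(-c2oc3c(OC)c(O)c(C)c(O)c3c(=O)c2OC)cc1 | target

Total step count: 6
Longest linear sequence: 6 steps (1 and 2 to 13)

Steps most likely to fail

1. Step 4. Instead of closing ring A, the chain may be cleaved by methoxide at a ketone that is momentarily not enolised (retro-Claisen), or the ester may stay inert because the neighbouring C2 position is held as its enolate. The fallback sets out from 2 and comes back to the route at 9; it raises the acylating power of the chain terminus and does without a nucleophilic base. Methoxyacetyl chloride and 2-methylpropane-2-thiol (pyridine, CH2Cl2, 0 °C) should give S-tert-butyl 2-methoxyethanethioate F1 as the chain starter. Its lithium enolate (LiN(iPr)2, THF, −78 °C) is acylated by 2 to S-tert-butyl 2-methoxy-3-oxopentanethioate F2 in the manner of step 1. Dianion acylation with 4 then gives S-tert-butyl 2-methoxy-4-methyl-3,5-dioxohexanethioate F3 as in step 2, and trianion acylation with 6 gives S-tert-butyl 2,8-dimethoxy-4-methyl-3,5,7-trioxooctanethioate F4 as in step 3. Treatment of F4 with Cs2CO3 in MeCN, a thioester Claisen condensation with 2-methylpropane-2-thiolate as the leaving group, should give 9.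

2. Step 6. Ring C may close with poor regioselectivity, through the hydroxyl beside the methyl group as well as the one beside the methoxy group, because the two ortho hydroxyls differ only in their outer neighbours. The fallback sets out from 11 and comes back to the route at 13; it replaces kinetic closure by thermodynamic equilibration with recycling. The wrong closure gives 5,7-dihydroxy-3,6-dimethoxy-2-(4-methoxyphenyl)-8-methyl-4H-chromen-4-one F5 beside 13. Because F5 keeps a free chelated hydroxyl next to the pyranone carbonyl, HCl in aqueous ethanol at reflux should reopen its ring C to 11 and reclose it in either sense (Wessely–Moser rearrangement). 13 is taken out of the equilibrium mixture by chromatography or crystallisation, and the recovered F5 is returned to the acid.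

3. Step 3. Proton transfer from the amide 6 to the trianion, or incomplete formation of the trianion, may return 5, and 7 may lactonise to a pyranone during work-up. The fallback sets out from 5 and comes back to the route at 7; it replaces the acylation by an aldol addition followed by oxidation. The same trianion is added to methoxyacetaldehyde at −78 °C, which should give methyl 7-hydroxy-2,8-dimethoxy-4-methyl-3,5-dioxooctanoate F6 after cold acidic work-up. Oxidation of F6 with 2-iodoxybenzoic acid in DMSO at rt then gives 7.

Further compounds
F1 | step 4 | S-tert-butyl 2-methoxyethanethioate | COCC(=O)SC(C)(C)C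
F2 | step 4 | S-tert-butyl 2-methoxy-3-oxopentanethioate | CCC(=O)C(OC)C(=O)SC(C)(C)C
F3 | step 4 | S-tert-butyl 2-methoxy-4-methyl-3,5-dioxohexanethioate | CC(=O)C(C)C(=O)C(OC)C(=O)SC(C)(C)C
F4 | step 4 | S-tert-butyl 2,8-dimethoxy-4-methyl-3,5,7-trioxooctanethioate | COCC(=O)CC(=O)C(C)C(=O)C(OC)C(=O)SC(C)(C)C
F5 | step 6 | 5,7-dihydroxy-3,6-dimethoxy-2-(4-methoxyphenyl)-8-methyl-4H-chromen-4-one | COc1ccc(cc1)-c1oc2c(C)c(O)c(OC)c(O)c2c(=O)c1OC
F6 | step 3 | methyl 7-hydroxy-2,8-dimethoxy-4-methyl-3,5-dioxooctanoate | COCC(O)CC(=O)C(C)C(=O)C(OC)C(=O)OC
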